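## Structural features

The target is a verticillane: a cyclohexanone (C1, C14, C13, C12, C11, C15) whose 1,3-related carbons C1 and C11 are bridged by the nine-carbon chain C2–C10. A twelve-membered carbocycle (C1–C11 plus C15) and the six-membered ring therefore share C1, C15 and C11 (bicyclo[9.3.1]pentadecane). The quaternary CMe2 carbon C15 lies between the two bridgeheads, whose chain bonds are trans on the six-membered ring (1R, 11S). The acetoxy carbon C10 (R) is the direct neighbour of C11, and the ketone C13 is conjugated with the exocyclic methylene C12=C18. Remote from this cluster are two trisubstituted epoxides: C3–C4 with C2 and C5 cis (3R,4S, the oxide of a Z-olefin) and C7–C8 with C6 and C9 trans (7R,8R, the oxide of an E-olefin). The fragile groups are the α-methylene ketone (Michael acceptor; C11–H is γ to the carbonyl, so base can move the double bond into the ring), the epoxides (acid, transannular opening) and the acetate (base, hydride). The real difficulty is twofold: closing a twelve-membered ring between arms that stand trans on a cyclohexane and are crowded by C15, and fixing two olefin geometries and two epoxide faces that no ring stereocentre can reach. The key step uses the fact that, once the epoxides are read as a 3Z,7E-1,5-diene, the C5–C6 bond joins two allylic methylenes (C5 next to C3=C4, C6 next to C7=C8) at the point of the macrocycle farthest from C15 and from every stereocentre.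

## Logic of the disconnections

36 is traced to 35 by cutting the acetyl C–O bond at C10, 35 to 34 by returning the C13 carbonyl to a carbinol, and 34 to 33 by adding two O–Si bonds. The acetate and the enone cannot survive carbanions and hydrides, so both oxygens travel as silyl ethers and are unveiled last, under non-acidic conditions. A C13 ketal was not used. It would have to be made from an α-methylene ketone (conjugate addition and double-bond migration compete), it would meet 21 in step 11, and its removal needs acid near a 1,5-diene or near epoxides. The demand is that step 19 oxidise the allylic C13 carbinol and leave the C10 carbinol.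

33 is traced to 32 by cutting the four C–O bonds of the two oxiranes. Four stereocentres are replaced by two olefin geometries that can be fixed in open-chain arms. The demand is that one oxidant take the right face of both trisubstituted olefins and spare C12=C18. Reagent control is chosen because one enantiomer of a chiral oxygen-transfer catalyst is predicted to give 7R,8R and 3R,4S together.

32 is traced to 31 by adding a C6–S bond, and 31 to 30 by cutting C5–C6. This is the only skeletal bond of the macrocycle made in the route and it is the farthest from C15. The cut turns a bridged bicycle into a cyclohexane with two arms, whose olefin geometries are then inherited unchanged. The demand is α-alkylation of the sulfonyl carbanion by SN2 at the primary bromide, intramolecular under dilution. Against the target, the arms of 30 and 31 have the correct configuration at C1, C10 and C11 and the correct 3Z and 7E geometries, so nothing in the stated skeletons needed changing. The only remarks are that C13 is a silyl ether here and that C6 of 31 is a transient, uncontrolled stereocentre.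

30 is traced to 28 (C5–Br back to C5–O), 28 to 27 (a primary O–Si bond) and 27 to 24 (C6–S back to C6–O). The sulfone must be in place before the bromide, because sulfinate 25 would displace either. A primary silyl ether therefore masks the C5 oxygen while C6 is converted. The demand is selective cleavage of one primary silyl ether beside two secondary ones.

24 is traced to 20 by cutting the C8–CH3 and C7–C6 bonds, which leaves a terminal alkyne. Syn carbometalation with 21 and capture by 22 is the most dependable way to an E-trisubstituted allylic alcohol. 20 goes back to 19 (three O–Si bonds) and 19 to 18 (ester and ketone reduced together). The demand is that no ester or ketone be present when 21 is used, which the reduction in step 9 ensures.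

18 is traced to 16 and 17 by cutting C9–C10. This creates the C10 carbinol beside C11, where Felkin–Anh control and the catalyst can be made to agree. 16 goes back to 14 by restoring a C10=C9 double bond as a 2-methylpropenyl group. A trisubstituted alkene is used in place of a second vinyl group so that ozone can single it out from the conjugated olefins. The demand is immediate use of 16, a β,γ-unsaturated aldehyde.

14 is traced to 12 (C12=C18 from loss of an amine), and 12 to 8, 9 and 10 by cutting C11–C10 and C12–C18. One operation sets C11 trans to C1 and marks C12 through the regiodefined enolate, so C12 never has to be distinguished from C14 later. The demand is addition anti to the C1 arm next to the quaternary carbon.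

8 is traced to 6 and 7 by cutting C3=C4 (Z-selective olefination). 6 goes back to 5 and 3 by removing the C3 oxygen from a vinyl group. The first vinyl group is used up before the second alkenyl group enters, so the two arms never have to be told apart. The demand is tolerance of the enone, met by reducing and re-oxidising it in steps 2 and 3.

3 is traced to 1 and 2 by cutting C1–C2. The achiral dienone is desymmetrised by a catalyst, and this single step is the source of all absolute configuration. The demand is mono-addition with high facial selectivity at a carbon beside a quaternary centre.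

## Other disconnections considered

Alternative 1: The cut is at both alkenyl–ring bonds at once, C1–C2 and C11–C10, which takes the six-membered ring back to 1 and two equivalents of 2. In the forward direction the catalyst of step 1 would be used with an excess of 2, so that both enone olefins are alkenylated and the same ligand steers the second addition to the trans, twofold-symmetric ketone A1.
- In its favour: both ring stereocentres come from one catalyst in one flask. Most of the minor enantiomer of the first addition should be diverted into the meso cis isomer, which should raise the enantiomeric purity of A1. Because C12 and C14 are homotopic in A1, the later α-methylenation raises no regiochemical question.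
- Against it here: the two vinyl groups of A1 are homotopic as well. After methylenation they differ only in their distance from C12, yet one must keep both carbons (C2, C3) and the other must lose one (C10 aldehyde). No reagent can be relied on to distinguish two neopentyl-type vinyl groups beside the C12 methylene.
- Comparison: both plans start from the same two compounds and form C1–C2 by the same carbometalation, so they are equal in starting materials and in the origin of absolute configuration. The alternative is the better in step count for the ring stereocentres (one step against steps 1 and 5) and in setting C11 by catalyst and not by substrate control. The chosen plan is the better afterwards, because the first vinyl group is consumed (steps 2 to 4) before a deliberately different alkenyl group enters. Neither addresses the macrocycle, so this is a different front end and not a rival to step 15.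

Alternative 2: The cut runs through C1–C2 and C11–C15, which opens both rings and leads to the acyclic (2Z,6E,10E)-geranylgeranyl diphosphate A3. In the forward direction a magnesium-dependent, ionisation-initiated diterpene cyclase would have to be engineered to accept the 2Z substrate, form both bonds and stop by loss of a proton from C18, giving triene A2 with C1 and C11 trans.
- In its favour: one step would deliver both rings, both bridgehead centres, the exocyclic methylene and (inherited from A3) both olefin geometries, without protecting groups.
- Against it: the enzyme is hypothetical as specified, and A2 carries no oxygen. C13 is allylic and might be reached, but C10 is allylic to no double bond while several allylic positions (C2, C5, C6, C9, C11 and the vinyl methyl groups) compete. A second selective enzyme would be needed for the 10R hydroxyl.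
- Comparison: on structure the alternative is far better for the carbon skeleton (one step against fifteen to 31) and equal in how olefin geometry is secured (built into an acyclic precursor in both). On mechanism it is a cationic cascade in an active site against an anionic SN2 closure that uses only established reactivity. On step economy it is better on paper, but only after two unsolved C–H oxidations, whereas the chosen plan brings the C13 and C10 oxygens in at steps 1 and 7. The final epoxidations would be the same problem in both.

Alternative 3: The cut is the C11–C12 bond of the six-membered ring, leading back to the acyclic alkynyl aldehyde A5, in which C1 and C13 are already stereocentres and C3 is a protected alcohol. In the forward direction a secondary amine would convert the C10 aldehyde into the C10=C11 enamine, a carbophilic gold or copper Lewis acid would activate the C12≡C18 alkyne, and 6-exo-dig attack with protodemetalation would give aldehyde A4.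
- In its favour: ring, exocyclic methylene and the C11 centre arise together under catalytic, nearly neutral conditions. The two arms are different from the start (C10 aldehyde, C3 ether), which the chosen plan can only achieve through the order of steps 2 to 7; on this point the alternative is the better. C13 is carried as a silyl ether, as in the chosen plan.
- Against it: A5 needs the quaternary C15 and two separately made stereocentres in an open chain, one of which (C13) is destroyed later. The enamine must form at a neopentyl methylene. The C1/C11 trans relationship rests on a chair-like transition state without an anchoring group. A4 is a β,γ-unsaturated aldehyde with an epimerisable C11, generated in the presence of an amine.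
- Comparison: both plans pass through the same kind of aldehyde (16 here) and are equal in that liability, although 16 is consumed at once under acid catalysis. On mechanism it is π-acid activation with an enamine nucleophile against conjugate additions under catalyst and substrate control. On step economy the chosen plan reaches 16 in seven steps from 1, and the alternative is unlikely to reach A5 and then A4 in fewer. It also leaves the macrocycle untouched and would still need step 15.

Key step: step 15

Assumption: the carbinol carbon C13 (from 4 and 5, then 19 to 34) and the sulfone carbon C6 of 31 are temporary centres that are removed in steps 3, 19 and 16. Their configuration does not matter and is left open in the SMILES, as is the acetal carbon of 15. Locants C1–C18 are those of the target throughout.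

## Route

Step 1
Reactants: 1 4,4-dimethylcyclohexa-2,5-dien-1-one; 2 potassium vinyltrifluoroborate, K[CH2=CHBF3]
Product: 3 (5S)-5-ethenyl-4,4-dimethylcyclohex-2-en-1-one
Conditions: [RhCl(C2H4)2]2 (3 mol%), (S)-BINAP (6.6 mol%), 2 (1.1 equiv), Et3N, dioxane/H2O 10:1, 60 °C
Reagents that add atoms: none
Why: Hayashi–Miyaura-type rhodium-catalysed asymmetric conjugate addition; the two enone olefins of 1 are homotopic, and by analogy with its facial preference on 2-cyclohexenone the (S)-BINAP–rhodium alkenyl species is expected to create the 5S centre (future C1). The boron reagent is kept limiting so that the reaction stops at mono-addition.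

Step 2
Reactants: 3 vinyl enone
Product: 5 (5R)-5-(2-hydroxyethyl)-4,4-dimethylcyclohex-2-en-1-ol as carbinol epimers, via bis-boron adduct 4 (not isolated)
Conditions: 9-BBN-H (3 equiv), THF, 0 °C → rt; then NaOH (aq), H2O2, 0 °C → rt
Reagents that add atoms: hydrogen peroxide OO
Why: Hydroboration–oxidation; 9-BBN-H adds to the monosubstituted vinyl group at its terminus and at the same time reduces the enone carbonyl 1,2, while the hindered ring olefin is too slow to react. The carbinol configuration is irrelevant because step 3 restores the ketone.

Step 3
Reactants: 5 diol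
Product: 6 2-[(1R)-2,2-dimethyl-5-oxocyclohex-3-en-1-yl]acetaldehyde
Conditions: Dess–Martin periodinane (2.6 equiv), NaHCO3, CH2Cl2, 0 °C → rt
Reagents that add atoms: none
Why: Dess–Martin oxidation converts the primary alcohol to the C3 aldehyde and the allylic alcohol back to the enone in one buffered operation; the stereocentre is not α to either carbonyl and is not at risk.

Step 4
Reactants: 6 keto aldehyde; 7 ethyl 2-[bis(2,2,2-trifluoroethoxy)phosphoryl]propanoate
Product: 8 ethyl (2Z)-4-[(1R)-2,2-dimethyl-5-oxocyclohex-3-en-1-yl]-2-methylbut-2-enoate
Conditions: 7 (1.2 equiv), KN(SiMe3)2, 18-crown-6, THF, −78 °C; then 6, −78 °C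
Reagents that add atoms: none
Why: Still–Gennari olefination; with the trifluoroethyl phosphonate and a dissociated potassium counter-ion the kinetic adduct eliminates fast and gives the Z-trisubstituted enoate (C3=C4). The aldehyde reacts far faster than the hindered enone.

Step 5
Reactants: 8 Z-enoate enone; 9 (2-methylprop-1-en-1-yl)magnesium bromide, (CH3)2C=CHMgBr; 10 N,N-dimethylmethaniminium iodide (Eschenmoser's salt)
Product: 12 ethyl (2Z)-4-[(1R,3R,4S)-4-[(dimethylamino)methyl]-2,2-dimethyl-3-(2-methylprop-1-en-1-yl)-5-oxocyclohexyl]-2-methylbut-2-enoate, via trimethylsilyl enol ether 11 (not isolated)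
Conditions: 9 (1.5 equiv), CuBr·SMe2 (10 mol%), Me3SiCl (2 equiv), THF, −78 °C; non-aqueous work-up; then 10 (1.3 equiv), CH2Cl2, rt; aq NaHCO3
Reagents that add atoms: none
Why: Copper-catalysed, Me3SiCl-accelerated conjugate addition; the alkenyl group should enter axially at the β-carbon anti to the pseudo-equatorial C1 arm, which sets C11 trans to C1, and the α-methyl enoate is a much poorer acceptor than the enone. The regiodefined silyl enol ether is then aminomethylated at C12 by a Mannich reaction (C12 configuration irrelevant).

Step 6
Reactants: 12 Mannich base
Product: 14 ethyl (2Z)-4-[(1R,3S)-2,2-dimethyl-4-methylidene-3-(2-methylprop-1-en-1-yl)-5-oxocyclohexyl]-2-methylbut-2-enoate, via ammonium iodide 13 (not isolated)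
Conditions: MeI (5 equiv), Et2O/CH2Cl2, rt; then NaHCO3 (aq), CH2Cl2, rt
Reagents that add atoms: none
Why: Exhaustive N-methylation followed by E1cB (Hofmann-type) loss of trimethylamine from the β-ammonio ketone gives the exocyclic enone C12=C18; bicarbonate is too weak to enolise towards C11.

Step 7
Reactants: 14 methylene ketone
Product: 16 ethyl (2Z)-4-[(1R,3S)-3-formyl-2,2-dimethyl-4-methylidene-5-oxocyclohexyl]-2-methylbut-2-enoate, via secondary ozonide 15 (not isolated)
Conditions: O3, CH2Cl2, −78 °C, Sudan Red 7B end point; then PPh3, −78 → 0 °C; used crude
Reagents that add atoms: ozone [O-][O+]=O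
Why: Ozonolysis; the electron-rich trisubstituted olefin reacts much faster than the two conjugated, electron-poor olefins, and the dye marks the end point. Reductive work-up gives the C10 aldehyde with C11 untouched, and the β,γ-unsaturated aldehyde is used at once.

Step 8
Reactants: 16 aldehyde; 17 4,4,5,5-tetramethyl-2-(propa-1,2-dien-1-yl)-1,3,2-dioxaborolane
Product: 18 ethyl (2Z)-4-[(1R,3S)-3-[(1R)-1-hydroxybut-3-yn-1-yl]-2,2-dimethyl-4-methylidene-5-oxocyclohexyl]-2-methylbut-2-enoate
Conditions: 17 (1.5 equiv), (R)-3,3′-bis(2,4,6-triisopropylphenyl)-1,1′-binaphthyl-2,2′-diyl hydrogen phosphate (10 mol%), 4 Å MS, toluene, −20 °C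
Reagents that add atoms: none
Why: Brønsted-acid-catalysed allenylboration (SE2′, closed six-membered transition state) gives the homopropargylic alcohol; Felkin–Anh attack with C15 anti to the nucleophile is on the Re face and gives 10R, and the catalyst enantiomer is the one expected to reinforce that face. Ketone and ester do not react with the boronate.

Step 9
Reactants: 18 homopropargylic alcohol
Product: 19 (2Z)-4-[(1R,3S)-5-hydroxy-3-[(1R)-1-hydroxybut-3-yn-1-yl]-2,2-dimethyl-4-methylidenecyclohexyl]-2-methylbut-2-en-1-ol (C13 epimers)
Conditions: i-Bu2AlH (6 equiv), CH2Cl2, −78 → −40 °C; aq KNaC4H4O6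
Reagents that add atoms: none
Why: i-Bu2AlH reduces the ester to the Z-allylic alcohol (C5) and the enone 1,2 to the allylic C13 carbinol in one operation, which removes every carbonyl before organoaluminium and carbanion chemistry.

Step 10
Reactants: 19 triol
Product: 20 tris(tert-butyldimethylsilyl) ether of 19 (O5, O10, O13)
Conditions: TBSOTf (4 equiv), 2,6-lutidine, CH2Cl2, −20 °C → rt
Reagents that add atoms: tert-butyldimethylsilyl trifluoromethanesulfonate CC(C)(C)[Si](C)(C)OS(=O)(=O)C(F)(F)F
Why: Silyl triflate with a hindered base silylates the primary, the allylic and the hindered C10 hydroxyl alike; the terminal alkyne is not affected.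

Step 11
Reactants: 20 tris-silyl alkyne; 21 trimethylaluminium, Me3Al; 22 paraformaldehyde, (CH2O)n
Product: 24 E-allylic alcohol with C6–OH and C8-methyl on the C11 arm and the three silyl ethers kept, via alkenyl dimethylalane 23 (not isolated)
Conditions: 21 (3 equiv), Cp2ZrCl2 (0.25 equiv), CH2Cl2, 0 °C → rt; volatiles removed; n-BuLi, THF, −78 °C; then 22, −78 °C → rt
Reagents that add atoms: none
Why: Negishi zirconium-catalysed carboalumination; methyl and aluminium add syn with methyl on the internal carbon, which fixes the E geometry of C7=C8. The alkenylalanate is then hydroxymethylated with retention.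

Step 12
Reactants: 24 E-allylic alcohol; 25 sodium benzenesulfinate, PhSO2Na
Product: 27 C6 allylic phenyl sulfone with the three silyl ethers kept, via C6 mesylate 26 (not isolated)
Conditions: MsCl, Et3N, CH2Cl2, −30 °C; then 25 (3 equiv), n-Bu4NI (cat.), DMF, rt
Reagents that add atoms: none
Why: Mesylation, then S-alkylation of the ambident sulfinate at the primary allylic carbon by SN2 in a dipolar solvent; the E olefin does not move.

Step 13
Reactants: 27 sulfone tris-silyl ether
Product: 28 C5 primary allylic alcohol with the C10 and C13 silyl ethers kept
Conditions: HF·pyridine, pyridine, THF, 0 °C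
Reagents that add atoms: none
Why: Buffered fluoride cleaves the unhindered primary silyl ether much faster than the two secondary ones, one of which is flanked by C11 and C15.

Step 14
Reactants: 28 C5 alcohol
Product: 30 seco C5 allylic bromide and C6 allylic phenyl sulfone (3Z,7E; 1R,10R,11S; O10 and O13 as silyl ethers), via C5 mesylate 29 (not isolated)
Conditions: MsCl, Et3N, THF, −40 °C; then LiBr (5 equiv), −40 → 0 °C; used at once
Reagents that add atoms: lithium bromide [Li+].[Br-]
Why: Displacement of the mesylate by bromide at the primary carbon (SN2) at low temperature keeps the Z geometry of C3=C4; the sulfone is inert.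

Step 15
Reactants: 30 seco bromide sulfone
Product: 31 macrocyclic C6 phenyl sulfone, (3Z,7E)-10,13-bis(tert-butyldimethylsilyloxy)-6-(phenylsulfonyl)verticilla-3,7,12(18)-triene (C6 epimers)
Conditions: KN(SiMe3)2 (2 equiv), THF, −78 °C; 30 added over 6 h to a final concentration of about 2 mM; then −78 → −20 °C
Reagents that add atoms: none
Why: The amide base removes a proton from C6, the only acidic site (α to sulfur and allylic; C13 and C10 are ethers and no carbonyl is present), and the potassium sulfonyl carbanion displaces bromide at C5 by SN2. The closest known reaction type is the alkylation of allylic sulfone carbanions with allylic halides that joins polyprenoid units, in its intramolecular form used to close macrocyclic terpenoid rings. The ring closes in the 12-exo-tet mode and forms the C5–C6 bond. The only new stereocentre is C6; nothing controls it and nothing needs to, because step 16 removes it. The step needs α- rather than γ-alkylation, which is secured because the charge sits beside sulfur and the γ-carbon C8 is fully substituted. It needs SN2 rather than SN2′, secured because C5 is primary while attack at C3 would give a strained ten-membered ring. Intramolecular reaction is secured by slow addition at high dilution, and low temperature holds back loss of HBr from the allylic bromide. Neither olefin takes part, so the 3Z and 7E geometries made in steps 4 and 11 are carried into the ring.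

Step 16
Reactants: 31 macrocyclic sulfone
Product: 32 (3Z,7E)-10,13-bis(tert-butyldimethylsilyloxy)verticilla-3,7,12(18)-triene (1R,10R,11S)
Conditions: PdCl2(dppp) (10 mol%), LiBHEt3 (3 equiv), THF, 0 °C → rt
Reagents that add atoms: none
Why: Zerovalent palladium formed in the flask ionises the allylic sulfone to a π-allyl complex, and hydride is delivered to the less substituted terminus C6, so C7=C8 stays in place and stays E. Both C6 epimers converge.

Step 17
Reactants: 32 macrocyclic diene
Product: 33 3,4:7,8-diepoxide of 32 (3R,4S,7R,8R; other centres as in 36)
Conditions: D-fructose-derived Shi ketone (0.6 equiv), KHSO5 (3 equiv, as the triple salt), K2CO3, n-Bu4NHSO4 (cat.), MeCN/dimethoxymethane/aq Na2B4O7 buffer (pH about 10.5), 0 °C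
Reagents that add atoms: potassium peroxymonosulfate OOS(=O)(=O)[O-].[K+]
Why: Shi epoxidation; the chiral dioxirane transfers oxygen through a spiro transition state, and with E-trisubstituted olefins the D-fructose-derived ketone gives the sense that corresponds to 7R,8R here. Attack on the geometrically corresponding face of the Z-olefin (trans pair C2 and the C4 methyl) gives 3R,4S. The hindered, less electron-rich C12=C18 should react more slowly.

Step 18
Reactants: 33 diepoxy bis-silyl ether
Product: 34 diepoxy 10,13-diol (C13 epimers)
Conditions: n-Bu4NF (6 equiv), THF, rt → 45 °C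
Reagents that add atoms: none
Why: Fluoride cleaves both silyl ethers under basic, non-acidic conditions that the trisubstituted epoxides tolerate; attack of either alkoxide on an epoxide would need a 4-exo or 5-endo closure.

Step 19
Reactants: 34 diepoxy diol
Product: 35 diepoxy 10-hydroxy 12(18)-en-13-one
Conditions: activated MnO2 (20 equiv), CH2Cl2, rt
Reagents that add atoms: none
Why: MnO2 oxidises allylic alcohols selectively, so the C13 carbinol gives the α-methylene ketone and the saturated, hindered C10 carbinol is left. The temporary C13 centre disappears.

Step 20
Reactants: 35 diepoxy hydroxy enone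
Product: 36 (1R,3R,4S,7R,8R,10R,11S)-10-acetoxy-3,4:7,8-diepoxyverticill-12(18)-en-13-one (target)
Conditions: Ac2O, DMAP (cat.), pyridine, CH2Cl2, 0 °C → rt
Reagents that add atoms: acetic anhydride CC(=O)OC(C)=O
Why: DMAP-catalysed acylation of the hindered secondary alcohol under non-acidic conditions that leave the epoxides and the enone intact; cyclisation of the hydroxyl onto C18 would be a disfavoured 5-endo-trig process.

## Compound list

1 | 4,4-dimethylcyclohexa-2,5-dien-1-one | CC1(C)C=CC(=O)C=C1 | starting material
2 | potassium vinyltrifluoroborate | C=C[B-](F)(F)F.[K+] | starting material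
3 | (5S)-5-ethenyl-4,4-dimethylcyclohex-2-en-1-one | O=C1C[C@@H](C=C)C(C)(C)C=C1 | intermediate
4 | bis-boron adduct: B-alkyl-9-BBN at C3 and O-(9-BBN) borinate at C13 (C13 epimers) | O(B1C2CCCC1CCC2)C1C[C@@H](CCB2C3CCCC2CCC3)C(C)(C)C=C1 | intermediate
5 | (5R)-5-(2-hydroxyethyl)-4,4-dimethylcyclohex-2-en-1-ol (carbinol epimers) | OC1C[C@@H](CCO)C(C)(C)C=C1 | intermediate
6 | 2-[(1R)-2,2-dimethyl-5-oxocyclohex-3-en-1-yl]acetaldehyde | O=C1C[C@@H](CC=O)C(C)(C)C=C1 | intermediate
7 | ethyl 2-[bis(2,2,2-trifluoroethoxy)phosphoryl]propanoate | CCOC(=O)C(C)P(=O)(OCC(F)(F)F)OCC(F)(F)F | starting material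
8 | ethyl (2Z)-4-[(1R)-2,2-dimethyl-5-oxocyclohex-3-en-1-yl]-2-methylbut-2-enoate | O=C1C[C@@H](C/C=C(C)\C(=O)OCC)C(C)(C)C=C1 | intermediate
9 | (2-methylprop-1-en-1-yl)magnesium bromide | CC(C)=C[Mg]Br | starting material
10 | N,N-dimethylmethaniminium iodide (Eschenmoser's salt) | C=[N+](C)C.[I-] | starting material
11 | ethyl (2Z)-4-[(1R,5R)-6,6-dimethyl-5-(2-methylprop-1-en-1-yl)-3-(trimethylsilyloxy)cyclohex-3-en-1-yl]-2-methylbut-2-enoate | C1=C(O[Si](C)(C)C)C[C@@H](C/C=C(C)\C(=O)OCC)C(C)(C)[C@@H]1C=C(C)C | intermediate
12 | ethyl (2Z)-4-[(1R,3R,4S)-4-[(dimethylamino)methyl]-2,2-dimethyl-3-(2-methylprop-1-en-1-yl)-5-oxocyclohexyl]-2-methylbut-2-enoate | CN(C)C[C@H]1C(=O)C[C@@H](C/C=C(C)\C(=O)OCC)C(C)(C)[C@@H]1C=C(C)C | intermediate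
13 | trimethylammonium iodide of 12 (N-methylated Mannich base) | C[N+](C)(C)C[C@H]1C(=O)C[C@@H](C/C=C(C)\C(=O)OCC)C(C)(C)[C@@H]1C=C(C)C.[I-] | intermediate
14 | ethyl (2Z)-4-[(1R,3S)-2,2-dimethyl-4-methylidene-3-(2-methylprop-1-en-1-yl)-5-oxocyclohexyl]-2-methylbut-2-enoate | C=C1C(=O)C[C@@H](C/C=C(C)\C(=O)OCC)C(C)(C)[C@@H]1C=C(C)C | intermediate
15 | secondary ozonide of 14: 5,5-dimethyl-1,2,4-trioxolan-3-yl group on C11 (acetal carbon epimers) | C=C1C(=O)C[C@@H](C/C=C(C)\C(=O)OCC)C(C)(C)[C@@H]1C1OOC(C)(C)O1 | intermediate
16 | ethyl (2Z)-4-[(1R,3S)-3-formyl-2,2-dimethyl-4-methylidene-5-oxocyclohexyl]-2-methylbut-2-enoate | C=C1C(=O)C[C@@H](C/C=C(C)\C(=O)OCC)C(C)(C)[C@@H]1C=O | intermediate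
17 | 4,4,5,5-tetramethyl-2-(propa-1,2-dien-1-yl)-1,3,2-dioxaborolane | C=C=CB1OC(C)(C)C(C)(C)O1 | starting material
18 | ethyl (2Z)-4-[(1R,3S)-3-[(1R)-1-hydroxybut-3-yn-1-yl]-2,2-dimethyl-4-methylidene-5-oxocyclohexyl]-2-methylbut-2-enoate | C=C1C(=O)C[C@@H](C/C=C(C)\C(=O)OCC)C(C)(C)[C@@H]1[C@@H](CC#C)O | intermediate
19 | (2Z)-4-[(1R,3S)-5-hydroxy-3-[(1R)-1-hydroxybut-3-yn-1-yl]-2,2-dimethyl-4-methylidenecyclohexyl]-2-methylbut-2-en-1-ol (C13 epimers) | C=C1C(O)C[C@@H](C/C=C(C)\CO)C(C)(C)[C@@H]1[C@@H](CC#C)O | intermediate
20 | tris(tert-butyldimethylsilyl) ether of 19 (O5, O10, O13) | C=C1C(O[Si](C)(C)C(C)(C)C)C[C@@H](C/C=C(C)\CO[Si](C)(C)C(C)(C)C)C(C)(C)[C@@H]1[C@@H](CC#C)O[Si](C)(C)C(C)(C)C | intermediate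
21 | trimethylaluminium | C[Al](C)C | starting material
22 | paraformaldehyde (formaldehyde source) | C=O | starting material
23 | (E)-alkenyl dimethylalane from 20: Al on C7, methyl on C8 | C=C1C(O[Si](C)(C)C(C)(C)C)C[C@@H](C/C=C(C)\CO[Si](C)(C)C(C)(C)C)C(C)(C)[C@@H]1[C@@H](C/C(C)=C/[Al](C)C)O[Si](C)(C)C(C)(C)C | intermediate
24 | E-allylic alcohol: C6–OH, 7E, tris-silyl ether (O5, O10, O13) | C=C1C(O[Si](C)(C)C(C)(C)C)C[C@@H](C/C=C(C)\CO[Si](C)(C)C(C)(C)C)C(C)(C)[C@@H]1[C@@H](C/C(C)=C/CO)O[Si](C)(C)C(C)(C)C | intermediate
25 | sodium benzenesulfinate | [Na+].[O-]S(=O)c1ccccc1 | starting material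
26 | C6 methanesulfonate of 24 | C=C1C(O[Si](C)(C)C(C)(C)C)C[C@@H](C/C=C(C)\CO[Si](C)(C)C(C)(C)C)C(C)(C)[C@@H]1[C@@H](C/C(C)=C/COS(C)(=O)=O)O[Si](C)(C)C(C)(C)C | intermediate
27 | C6 allylic phenyl sulfone, tris-silyl ether (O5, O10, O13) | C=C1C(O[Si](C)(C)C(C)(C)C)C[C@@H](C/C=C(C)\CO[Si](C)(C)C(C)(C)C)C(C)(C)[C@@H]1[C@@H](C/C(C)=C/CS(=O)(=O)c1ccccc1)O[Si](C)(C)C(C)(C)C | intermediate
28 | C5 primary Z-allylic alcohol, C6 sulfone, O10 and O13 silyl ethers | C=C1C(O[Si](C)(C)C(C)(C)C)C[C@@H](C/C=C(C)\CO)C(C)(C)[C@@H]1[C@@H](C/C(C)=C/CS(=O)(=O)c1ccccc1)O[Si](C)(C)C(C)(C)C | intermediate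
29 | C5 methanesulfonate of 28 | C=C1C(O[Si](C)(C)C(C)(C)C)C[C@@H](C/C=C(C)\COS(C)(=O)=O)C(C)(C)[C@@H]1[C@@H](C/C(C)=C/CS(=O)(=O)c1ccccc1)O[Si](C)(C)C(C)(C)C | intermediate
30 | seco C5 allylic bromide / C6 allylic phenyl sulfone, O10 and O13 silyl ethers (3Z,7E; 1R,10R,11S) | C=C1C(O[Si](C)(C)C(C)(C)C)C[C@@H](C/C=C(C)\CBr)C(C)(C)[C@@H]1[C@@H](C/C(C)=C/CS(=O)(=O)c1ccccc1)O[Si](C)(C)C(C)(C)C | intermediate
31 | (3Z,7E)-10,13-bis(tert-butyldimethylsilyloxy)-6-(phenylsulfonyl)verticilla-3,7,12(18)-triene (C6 and C13 epimers; C1, C10, C11 as in 36) | C=C1C(O[Si](C)(C)C(C)(C)C)C[C@H]2C/C=C(C)\CC(S(=O)(=O)c3ccccc3)/C=C(C)/C[C@@H](O[Si](C)(C)C(C)(C)C)[C@H]1C2(C)C | intermediate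
32 | (3Z,7E)-10,13-bis(tert-butyldimethylsilyloxy)verticilla-3,7,12(18)-triene (C1, C10, C11 as in 36) | C=C1C(O[Si](C)(C)C(C)(C)C)C[C@H]2C/C=C(C)\CC/C=C(C)/C[C@@H](O[Si](C)(C)C(C)(C)C)[C@H]1C2(C)C | intermediate
33 | 3,4:7,8-diepoxy-10,13-bis(tert-butyldimethylsilyloxy)verticill-12(18)-ene (3R,4S,7R,8R; C1, C10, C11 as in 36) | C=C1C(O[Si](C)(C)C(C)(C)C)C[C@H]2C[C@H]3O[C@@]3(C)CC[C@H]3O[C@]3(C)C[C@@H](O[Si](C)(C)C(C)(C)C)[C@H]1C2(C)C | intermediate
34 | 3,4:7,8-diepoxyverticill-12(18)-ene-10,13-diol (C13 epimers; other centres as in 36) | C=C1C(O)C[C@H]2C[C@H]3O[C@@]3(C)CC[C@H]3O[C@]3(C)C[C@@H](O)[C@H]1C2(C)C | intermediate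
35 | 3,4:7,8-diepoxy-10-hydroxyverticill-12(18)-en-13-one (centres as in 36) | C=C1C(=O)C[C@H]2C[C@H]3O[C@@]3(C)CC[C@H]3O[C@]3(C)C[C@@H](O)[C@H]1C2(C)C | intermediate
36 | (1R,3R,4S,7R,8R,10R,11S)-10-acetoxy-3,4:7,8-diepoxyverticill-12(18)-en-13-one | C=C1C(=O)C[C@H]2C[C@H]3O[C@@]3(C)CC[C@H]3O[C@]3(C)C[C@@H](OC(C)=O)[C@H]1C2(C)C | target

## Step count and least certain steps

Total step count: 20. Longest linear sequence: 20 steps (1 to 36); every other input is a commercial reagent.

Step 15 (key step). The most likely failure is that ring closure is outrun by intermolecular alkylation (oligomer formation) or by base-induced loss of HBr from the allylic bromide. The two arms stand trans on the cyclohexane and must fold across a face crowded by C15 and two silyloxy groups, so the reactive conformer may be thinly populated. The fallback forms the same C5–C6 bond without a carbanion, by nickel-mediated reductive coupling of two allylic bromides. It sets out from 24. Buffered HF·pyridine removes the primary silyl ether to give the bis-allylic diol F1. Mesylation and LiBr convert both primary hydroxyls to the bis-allylic dibromide F2. Slow addition of F2 to Ni(CO)4 in N-methylpyrrolidone at 50 °C under high dilution should close the ring through a bis-allylnickel species, coming back to the route at 32 with no sulfone to remove. Its own weakness would be partial loss of olefin geometry in the allylnickel intermediates.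

Step 1. Two things can go wrong: over-addition, because the second enone of 3 is not much less reactive than the first, and insufficient facial discrimination at a β-carbon flanked by a quaternary centre. The fallback changes the metal and the nucleophile class: copper-catalysed conjugate addition of divinylzinc (from vinylmagnesium bromide and ZnCl2) with Cu(OTf)2 and a chiral phosphoramidite ligand, a system suited to desymmetrising 4,4-disubstituted cyclohexadienones in which the zinc enolate formed resists a second addition. It sets out from 1 and comes back at 3; it makes no new compound (entry F0).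

Step 7. The risks are loss of chemoselectivity (ozone also attacking the enoate or the enone olefin once the trisubstituted olefin is consumed) and over-oxidation, together with epimerisation at C11 or migration of C12=C18 in the β,γ-unsaturated aldehyde during handling. The fallback replaces ozone by a two-stage cleavage that depends on nucleophilicity only. It sets out from 14. One equivalent of mCPBA at 0 °C should epoxidise only the electron-rich 2-methylpropenyl group to give the trisubstituted epoxide F3. Periodic acid in ether then cleaves F3 directly to the aldehyde and acetone, coming back to the route at 16, which is again used without purification.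

Step 17. The most likely failure is poor facial selectivity: the macrocycle may expose only one face of one or both olefins and override the dioxirane (mismatched reagent and substrate preference), giving epoxide diastereomers. The fallback gives up reagent control and epoxidises the final, unprotected diene under substrate control, where the conformation is that of the natural skeleton. It sets out from 32. n-Bu4NF gives the diene diol F4, MnO2 gives the hydroxy dienone F5, and acetylation gives the acetoxy dienone F6. mCPBA (2.2 equiv, NaHCO3, CH2Cl2, 0 °C) then attacks the two trisubstituted olefins from the periphery and spares the electron-poor enone olefin, coming back at 36. Each approach serves as the check on the other.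

Step 19. The risk is sluggish oxidation of an allylic alcohol whose olefin is only an exocyclic methylene, leading to long contact times, partial oxidation at C10 or cyclisation of the C10 hydroxyl onto the new enone. The fallback separates the two hydroxyls by protection instead of by oxidant selectivity. It sets out from 34. Triethylsilyl chloride and imidazole should silylate the less hindered C13 hydroxyl to give the 13-triethylsilyl ether F7. Acetylation of C10 gives the acetate F8, and buffered n-Bu4NF frees C13 to give the 13-hydroxy acetate F9. Dess–Martin oxidation then comes back to the route at 36.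

## Further compounds

F1 | step 15 | bis-allylic diol: C5–OH and C6–OH, O10 and O13 silyl ethers (3Z,7E) | C=C1C(O[Si](C)(C)C(C)(C)C)C[C@@H](C/C=C(C)\CO)C(C)(C)[C@@H]1[C@@H](C/C(C)=C/CO)O[Si](C)(C)C(C)(C)C
F2 | step 15 | bis-allylic dibromide: C5–Br and C6–Br, O10 and O13 silyl ethers (3Z,7E) | C=C1C(O[Si](C)(C)C(C)(C)C)C[C@@H](C/C=C(C)\CBr)C(C)(C)[C@@H]1[C@@H](C/C(C)=C/CBr)O[Si](C)(C)C(C)(C)C
F0 | step 1 | none | none
F3 | step 7 | epoxide of the 2-methylpropenyl group of 14 (3,3-dimethyloxiran-2-yl on C11; oxirane CH epimers) | C=C1C(=O)C[C@@H](C/C=C(C)\C(=O)OCC)C(C)(C)[C@@H]1C1OC1(C)C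
F4 | step 17 | (3Z,7E)-verticilla-3,7,12(18)-triene-10,13-diol (C13 epimers) | C=C1C(O)C[C@H]2C/C=C(C)\CC/C=C(C)/C[C@@H](O)[C@H]1C2(C)C
F5 | step 17 | (3Z,7E)-10-hydroxyverticilla-3,7,12(18)-trien-13-one | C=C1C(=O)C[C@H]2C/C=C(C)\CC/C=C(C)/C[C@@H](O)[C@H]1C2(C)C
F6 | step 17 | (3Z,7E)-10-acetoxyverticilla-3,7,12(18)-trien-13-one | C=C1C(=O)C[C@H]2C/C=C(C)\CC/C=C(C)/C[C@@H](OC(C)=O)[C@H]1C2(C)C
F7 | step 19 | 3,4:7,8-diepoxy-13-(triethylsilyloxy)verticill-12(18)-en-10-ol (C13 epimers) | C=C1C(O[Si](CC)(CC)CC)C[C@H]2C[C@H]3O[C@@]3(C)CC[C@H]3O[C@]3(C)C[C@@H](O)[C@H]1C2(C)C
F8 | step 19 | 10-acetoxy-3,4:7,8-diepoxy-13-(triethylsilyloxy)verticill-12(18)-ene (C13 epimers) | C=C1C(O[Si](CC)(CC)CC)C[C@H]2C[C@H]3O[C@@]3(C)CC[C@H]3O[C@]3(C)C[C@@H](OC(C)=O)[C@H]1C2(C)C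
F9 | step 19 | 10-acetoxy-3,4:7,8-diepoxyverticill-12(18)-en-13-ol (C13 epimers) | C=C1C(O)C[C@H]2C[C@H]3O[C@@]3(C)CC[C@H]3O[C@]3(C)C[C@@H](OC(C)=O)[C@H]1C2(C)C
A1 | alternative 1 | (3S,5S)-3,5-diethenyl-4,4-dimethylcyclohexan-1-one | O=C1C[C@@H](C=C)C(C)(C)[C@H](C=C)C1
A2 | alternative 2 | (3Z,7E)-verticilla-3,7,12(18)-triene, C1 and C11 trans | C=C1CC[C@H]2C/C=C(C)\CC/C=C(C)/CC[C@H]1C2(C)C
A3 | alternative 2 | (2Z,6E,10E)-geranylgeranyl diphosphate | CC(C)=CCC/C(C)=C/CC/C(C)=C/CC/C(C)=C\COP(=O)(O)OP(=O)(O)O
A4 | alternative 3 | 2-methylenecyclohexanecarbaldehyde with O13 silyl ether and C3 p-methoxybenzyl ether, C1 and C11 trans | C=C1[C@H](O[Si](C)(C)C(C)(C)C)C[C@@H](CCOCc2ccc(OC)cc2)C(C)(C)[C@@H]1C=O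
A5 | alternative 3 | acyclic alkynyl aldehyde: C10 aldehyde, C12≡C18 alkyne, O13 silyl ether, C3 p-methoxybenzyl ether | C#C[C@H](O[Si](C)(C)C(C)(C)C)C[C@@H](CCOCc1ccc(OC)cc1)C(C)(C)CC=O
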